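The numbers in the tables were computed on assumed constants, and the scatter is random.

Dawn holds a small charge of substrate, 0.20 M, so I ask what a target made there has to fear.

| flask | substrate | reagent | free catalyst | remark | time |
|---|---|---|---|---|---|
| grey | 0.80 M | 0.37 M | 1.6 mM | run made earlier |  |
| teal | 0.80 M | 1.6 M | 1.6 mM | run made earlier |  |
| amber | 0.80 M | 0.48 M | 1.3 mM | run made earlier |  |
| dawn | 0.20 M | 2.00 M | 1.0 mM |  | 15 min |
| dusk | 0.80 M | 0.480 M | 1.6 mM |  | 15 min |

- grey (time / min: target / %, substrate / %): 3.00: 10, 79; 6.00: 20, 64; 10.0: 22, 52; 12.0: 19, 40; 15.0: 20, 34
- teal (time / min: target / %, substrate / %): 1.33: 7, 90; 2.50: 10, 84; 4.00: 19, 72; 8.00: 25, 48; 15.0: 32, 19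
- amber (time / min: target / %, substrate / %): 1.33: 3, 94; 2.50: 9, 85; 4.00: 16, 79; 8.00: 18, 62; 15.0: 22, 33

(scatter of a reading: 2 percentage points)

- which one finishes higher in amount of target, in percent of the substrate charged ("neither" within 2 percentage points) (dawn / dusk / neither)
- amount of target at the end, in percent of the substrate charged, dawn
- amount of target at the end, in percent of the substrate charged, dusk

I call the gap what is missing from the charge once substrate and target are counted. I suppose that a substrate meets a target and both are lost. A flask with no meetings then keeps a gap of zero, the zero of my scale, and the gap grows with the product of the two shares. In teal from 8.00 min to 15.0 min, the gain in gap, divided by the mean product and multiplied by 15 min, gives 4.94. This is the pairing number: the gap gained over the time per unit of mean product, which I take as proportional to the charge. Amber, with other reagent and catalyst, reads 5.64.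

Dawn's charge gives 1.23. If the shares run straight, crossing symmetrically, the mean product is one sixth, so the gap is 20.6 %. Teal's average catalyst rate, scaled to dawn's catalyst, covers 1.41 charges, so my first figure counts the substrate as used up and gives 79.4 % target.

The weak link is that this rate was earned on thick substrate. If teal's late rate follows substrate, my estimate is that dawn keeps 48.7 % of its substrate against the catalyst path. I take half of that as left, and commit to 55.1 % for dawn. For dusk I stay near the ends of grey and amber, 20 % and 22 %.

The forecast says dawn, with dawn at 30 % (18 % to 42 %) and dusk at 22 % (19 % to 26 %): “This is uncertain because the stall mechanism is not established”. My dawn figure is higher.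

Dawn ends at 68.0 % and dusk at 26.1 %, so dawn finishes higher.

    catalyst intermediate C ⇌ catalyst intermediate D (K = 0.730, k = 130 /min)
    substrate + target → side product (k = 0.210 /M/min)
    catalyst intermediate A ⇌ released group + catalyst intermediate B (K = 0.260 M, k = 300 /min)
    reagent + free catalyst → catalyst intermediate A (k = 390 /M/min)
    substrate + catalyst intermediate B → catalyst intermediate C (k = 240 /M/min)
    catalyst intermediate D ⇌ free catalyst + target (K = 0.940 M, k = 140 /min)

From grey, changing substrate alone to dawn's gives 78.8 %, reagent alone 33.3 %, and catalyst alone 15.7 %. With dawn's final shares on straight lines, the pairing number gives 17.5 %, against 19.3 % of side product.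

In one more flask, like dusk but with 6.4 × 10⁻⁴ M of free catalyst, the same reckoning on its final shares gives 20.9 %. The flask holds more side product than that, 29.3 %.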